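Ring B, with C17 on C8 and a three-carbon unit on C5, is a p-menthane and is bought as (S)-carvone, whose stereocentre becomes C5 and relays C10, C2, C7 and C9. Everything rests on the C3–C4 disconnection of ring A, where the C2 oxygen sits between two methylenes that end at the fully substituted carbons C10 and C4. In one operation, protonation turns the isopropenyl group into the gem-dimethyl C4 cation, the 2-chloroallyl arm on C10 captures it through C3, and the chloro cation collapses to the C2 ketone of a trans-decalin. The precursor is a monocyclic enone whose vinyl chloride served as latent ketone during side-chain attachment.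

Key step: step 5

Remark: labdane numbering (C1–C20) is used for all intermediates. The target is read as the ent-labdane (2S,5R,9R,10R,13E) with an axial 2-acetoxy group cis to C20. Compound 5 is taken as a catalogue compound.

Step 1
Reactants: 1 (S)-(+)-carvone
Product: 2 (5S,6R)-6-methylcarvone (new methyl = C20, drawn trans to the isopropenyl group; carried on as the epimer mixture at this centre)
Conditions: LiN(i-Pr)2, THF, -78 °C; MeI, -78 to 0 °C
Reagents that add atoms: iodomethane, CI
Why: Kinetic deprotonation at the only alpha' position (C10) and SN2 methylation (enolate alkylation) should install C20; the new centre forms mainly trans to the isopropenyl group but is planarised again in step 2, so its configuration is of no consequence.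

Step 2
Reactants: 2 6-methylcarvone; 3 2,3-dichloroprop-1-ene
Product: 4 (5R,6R)-6-(2-chloroprop-2-en-1-yl)-2,6-dimethyl-5-(prop-1-en-2-yl)cyclohex-2-en-1-one (chloroallyl arm trans, C20 cis to the isopropenyl group)
Conditions: LiN(i-Pr)2, THF-DMPU, -78 °C; 3, -78 °C to rt
Reagents that add atoms: none
Why: In this enolate alkylation the fully substituted cross-conjugated lithium dienolate should be attacked by the allylic chloride on the face anti to the neighbouring C5 isopropenyl group, which sets quaternary C10 with C1 trans and C20 cis to that group.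

Step 3
Reactants: 5 (4-bromobut-1-yn-1-yl)trimethylsilane; 4 dialkylated carvone
Product: 7 tertiary allylic alcohol at C9 bearing the 4-(trimethylsilyl)but-3-ynyl chain (C11–C14), via butynyl Grignard reagent 6 (not isolated)
Conditions: 5, Mg, THF, rt; CeCl3, THF, -78 °C; 4, -78 to 0 °C; aq NH4Cl
Reagents that add atoms: none
Why: In this Imamoto-type organocerium 1,2-addition the weakly basic, oxophilic reagent should add to the hindered C9 carbonyl instead of enolising it and should leave the vinyl chloride untouched; the C9 carbinol configuration is irrelevant because C9 becomes trigonal in step 4.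

Step 4
Reactants: 7 tertiary allylic alcohol
Product: 8 (4R,5R)-4-(2-chloroprop-2-en-1-yl)-2,4-dimethyl-5-(prop-1-en-2-yl)-3-[4-(trimethylsilyl)but-3-yn-1-yl]cyclohex-2-en-1-one (C7 ketone, C8=C9 alkene)
Conditions: pyridinium chlorochromate [C5H5NH][CrO3Cl], NaOAc, 4 Å molecular sieves, CH2Cl2, rt
Reagents that add atoms: pyridinium chlorochromate, [O-][Cr](=O)(=O)Cl.c1cc[nH+]cc1
Why: In this Babler–Dauben oxidative 1,3-transposition the chromate ester of the only allylic arm should shift by a [3,3] process from C9 to C7 and be oxidised there, giving the C7 enone without forming a stereocentre.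

Step 5
Reactants: 8 monocyclic chloroallyl isopropenyl enone
Product: 10 (5R,10R)-15,16-dinor-ent-labd-8-en-13-yne-2,7-dione (trans-fused), via silylated bicyclic enedione 9 (not isolated)
Conditions: HCO2H-H2O (95:5), 50 °C; evaporate; then K2CO3, MeOH, rt
Reagents that add atoms: water, O
Why: Markovnikov protonation of the isopropenyl group gives the tertiary C4 cation, whose two methyl groups are C18 and C19; the terminal carbon C3 of the chloroalkene attacks it, and the chlorine-stabilised C2 cation takes up water and loses HCl to leave the C2 ketone. The closest known reaction type is the Lansbury chloro-olefin annulation, a cation-olefin cyclisation in which a vinyl chloride is the ketone-equivalent terminator. Ring A closes in the 6-endo-trig mode with respect to C2=C3, since the 5-exo alternative would need a primary cation. No new stereocentre is formed (C4 carries two methyl groups, C2 is trigonal); the trans ring fusion is relayed from C5 and C10, whose trans arms can meet only in the diequatorial, chair-like arrangement. The step needs chemoselective protonation, which the substrate secures because the C8=C9 alkene is deactivated by the C7 carbonyl, the chloroalkene is deactivated by chlorine, and the silylalkyne is less basic and could only close a medium ring. K2CO3 in MeOH then cleaves the alkynyl C–Si bond, so that any partial protodesilylation in the acid converges on 10.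

Step 6
Reactants: 10 bicyclic enedione
Product: 11 (2S,5R,7R,10R)-15,16-dinor-ent-labd-8-en-13-yne-2,7-diol (2-OH axial and cis to C20; 7-OH pseudo-equatorial and on the C20 face)
Conditions: NaBH4, CeCl3·7H2O, MeOH, -40 to 0 °C
Reagents that add atoms: none
Why: In this Luche reduction hydride should reach C2 only from the equatorial side, because the axial trajectory is blocked by the syn-axial C20 and C4 methyl groups (axial alcohol), and should add 1,2 to the enone axially at C7 from the face anti to C20 (pseudo-equatorial alcohol).

Step 7
Reactants: 11 diol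
Product: 14 (2S,5R,9R,10R)-15,16-dinor-ent-labd-7-en-13-yn-2-ol, via allylic sulfonylhydrazine 12 (not isolated), via allylic diazene 13 (not isolated)
Conditions: PPh3, DEAD, 2-nitrobenzenesulfonylhydrazide, N-methylmorpholine, -30 °C; then rt
Reagents that add atoms: none
Why: In this Myers reductive allylic transposition, Mitsunobu displacement with inversion should place nitrogen at C7 on the face anti to C20, and after loss of the sulfinic acid the retro-ene loss of N2 delivers hydrogen suprafacially to C9 on that face, which sets C9 and moves the alkene to C7=C8, while the crowded axial 2-OH should not be activated.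

Step 8
Reactants: 14 alkynol
Product: 17 (2S,5R,9R,10R,13E)-ent-labda-7,13-diene-2,15-diol, via alkenylalane 15 (not isolated), via lithium alanate 16 (not isolated)
Conditions: AlMe3, Cp2ZrCl2 (25 mol %), CH2Cl2, 0 °C to rt; evaporate; n-BuLi, THF-hexane, -78 to 0 °C; (CH2O)n, rt; aq KNaC4H4O6
Reagents that add atoms: trimethylaluminium, C[Al](C)C; paraformaldehyde (as formaldehyde), C=O
Why: Negishi zirconium-catalysed carboalumination adds methyl (C16) and aluminium syn across the terminal alkyne with methyl on C13, and hydroxymethylation of the derived alanate with retention adds C15, so the 13E geometry is set stereospecifically while the 2-OH is merely carried as its aluminium alkoxide.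

Step 9
Reactants: 17 diol
Product: 18 target, (2S,5R,9R,10R,13E)-ent-labda-7,13-diene-2,15-diyl diacetate
Conditions: Ac2O, DMAP, pyridine, rt to 40 °C
Reagents that add atoms: acetic anhydride, CC(=O)OC(C)=O
Why: DMAP-catalysed acylation should esterify the primary allylic and the hindered axial secondary alcohol in one operation without touching any stereocentre.

Compound list
1 | (S)-(+)-carvone | CC1=CC[C@@H](CC1=O)C(C)=C | starting material
2 | (5S,6R)-6-methylcarvone (major epimer drawn) | O=C1C(C)=CC[C@H](C(C)=C)[C@H]1C | intermediate
3 | 2,3-dichloroprop-1-ene | ClCC(Cl)=C | starting material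
4 | (5R,6R)-6-(2-chloroprop-2-en-1-yl)-2,6-dimethyl-5-(prop-1-en-2-yl)cyclohex-2-en-1-one | O=C1C(C)=CC[C@H](C(C)=C)[C@@]1(C)CC(Cl)=C | intermediate
5 | (4-bromobut-1-yn-1-yl)trimethylsilane | C[Si](C)(C)C#CCCBr | starting material
6 | [4-(trimethylsilyl)but-3-yn-1-yl]magnesium bromide | C[Si](C)(C)C#CCC[Mg]Br | intermediate
7 | (5R,6R)-6-(2-chloroprop-2-en-1-yl)-2,6-dimethyl-5-(prop-1-en-2-yl)-1-[4-(trimethylsilyl)but-3-yn-1-yl]cyclohex-2-en-1-ol (carbinol centre unassigned, erased in step 4) | OC1(CCC#C[Si](C)(C)C)C(C)=CC[C@H](C(C)=C)[C@@]1(C)CC(Cl)=C | intermediate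
8 | (4R,5R)-4-(2-chloroprop-2-en-1-yl)-2,4-dimethyl-5-(prop-1-en-2-yl)-3-[4-(trimethylsilyl)but-3-yn-1-yl]cyclohex-2-en-1-one | C[Si](C)(C)C#CCCC1=C(C)C(=O)C[C@H](C(C)=C)[C@@]1(C)CC(Cl)=C | intermediate
9 | (5R,10R)-14-trimethylsilyl-15,16-dinor-ent-labd-8-en-13-yne-2,7-dione | C[Si](C)(C)C#CCCC1=C(C)C(=O)C[C@@H]2C(C)(C)CC(=O)C[C@@]12C | intermediate
10 | (5R,10R)-15,16-dinor-ent-labd-8-en-13-yne-2,7-dione | C#CCCC1=C(C)C(=O)C[C@@H]2C(C)(C)CC(=O)C[C@@]12C | intermediate
11 | (2S,5R,7R,10R)-15,16-dinor-ent-labd-8-en-13-yne-2,7-diol | C#CCCC1=C(C)[C@H](O)C[C@@H]2C(C)(C)C[C@H](O)C[C@@]12C | intermediate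
12 | C7 N-(2-nitrobenzenesulfonyl)hydrazine (inverted at C7) | C#CCCC1=C(C)[C@@H](N(N)S(=O)(=O)c3ccccc3[N+](=O)[O-])C[C@@H]2C(C)(C)C[C@H](O)C[C@@]12C | intermediate
13 | C7 allylic diazene | C#CCCC1=C(C)[C@@H](N=N)C[C@@H]2C(C)(C)C[C@H](O)C[C@@]12C | intermediate
14 | (2S,5R,9R,10R)-15,16-dinor-ent-labd-7-en-13-yn-2-ol | C#CCC[C@@H]1C(C)=CC[C@@H]2C(C)(C)C[C@H](O)C[C@@]12C | intermediate
15 | (E)-alkenyldimethylalane, 2-O-dimethylaluminium alkoxide | C[Al](C)/C=C(\C)CC[C@@H]1C(C)=CC[C@@H]2C(C)(C)C[C@H](O[Al](C)C)C[C@@]12C | intermediate
16 | lithium n-butyl(alkenyl)dimethylalanate of 15 | [Li+].CCCC[Al-](C)(C)/C=C(\C)CC[C@@H]1C(C)=CC[C@@H]2C(C)(C)C[C@H](O[Al](C)C)C[C@@]12C | intermediate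
17 | (2S,5R,9R,10R,13E)-ent-labda-7,13-diene-2,15-diol | OC/C=C(\C)CC[C@@H]1C(C)=CC[C@@H]2C(C)(C)C[C@H](O)C[C@@]12C | intermediate
18 | (2S,5R,9R,10R,13E)-ent-labda-7,13-diene-2,15-diyl diacetate | CC(=O)OC/C=C(\C)CC[C@@H]1C(C)=CC[C@@H]2C(C)(C)C[C@H](OC(C)=O)C[C@@]12C | target

Total step count: 9. Longest linear sequence: 9 (fully linear from 1; 3 and 5 are purchased).

Steps most likely to fail

Step 5 (key step). The C4 cation may lose a proton toward C5 and drain into conjugated dienone isomers before ring A closes. The warm protic medium may also hydrate the alkyne. The fallback sets out from 8 and comes back at 9. Dry HCl in CH2Cl2 at 0 °C should add to the isopropenyl group to give the tertiary chloride F1. SnCl4 in CH2Cl2 at -78 °C should ionise it and close ring A by Lewis-acid alkylation of the chloroalkene with chloride return. This is the reaction type of tert-butyl chloride with vinyl chloride, and it should give the geminal dichloride F2. AgNO3 in aqueous acetone should hydrolyse it to 9, which is desilylated to 10 as in step 5.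

Step 7. The activated C7 alcohol may eliminate to a homoannular diene, or may be displaced too slowly next to the tetrasubstituted alkene. The fallback sets out from 11 and comes back at 14. ClCO2Me and pyridine at 0 °C should acylate only the less hindered allylic alcohol to give the allylic methyl carbonate F3. Tsuji formate hydrogenolysis follows (Pd2(dba)3, PBu3, HCO2H, Et3N, THF). Zerovalent palladium should ionise F3 anti to the carbonate, and hydride should pass from palladium to the more substituted terminus C9 on the face anti to C20, giving the same C9 configuration and the C7=C8 alkene.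

Step 4. The crowded tertiary carbinol may dehydrate to dienes, or may fail to form the chromate ester. The fallback sets out from 7 and comes back at 8. Catalytic Re2O7 in Et2O at 0 °C should isomerise 7 without oxidation to the more stable secondary allylic alcohol F4, which has the tetrasubstituted C8=C9 alkene and forms as C7 epimers. Dess–Martin periodinane in CH2Cl2 should then oxidise it to 8.

Further compounds
F1 | step 5 | tertiary chloride (HCl adduct of 8 at the isopropenyl group) | C[Si](C)(C)C#CCCC1=C(C)C(=O)C[C@H](C(C)(C)Cl)[C@@]1(C)CC(Cl)=C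
F2 | step 5 | (5R,10R)-2,2-dichloro-14-trimethylsilyl-15,16-dinor-ent-labd-8-en-13-yn-7-one | C[Si](C)(C)C#CCCC1=C(C)C(=O)C[C@@H]2C(C)(C)CC(Cl)(Cl)C[C@@]12C
F3 | step 7 | C7 methyl carbonate of 11 | C#CCCC1=C(C)[C@H](OC(=O)OC)C[C@@H]2C(C)(C)C[C@H](O)C[C@@]12C
F4 | step 4 | secondary allylic alcohol (C7 epimers) corresponding to 8 | C[Si](C)(C)C#CCCC1=C(C)C(O)C[C@H](C(C)=C)[C@@]1(C)CC(Cl)=C
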